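**Strategy**

The route rests on cutting ring C between C3 and C4. The C4 ketone with its C3 methylene is equivalent to a C3=C4 enol ether, and that olefin is closed by ring-closing metathesis between a vinyl group on C2 and the silyl enol ether of an acetyl group at C4a of ring A. One operation forms the C3–C4 bond and the pyranone ring at the flavanone oxidation level, without touching the C2–O1 stereocentre, which is set earlier by an iridium-catalysed branched-selective allylic etherification. The precursor is the (S)-1-arylallyl ether of a 3,5-diprenyl-2-hydroxyacetophenone silyl enol ether that already carries all three prenyl groups and two methoxymethyl ethers.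

Key step: step 11

Remark: the (Sa,Sc,Sc) antipode of the phosphoramidite is assumed to deliver the (S)-ether in step 9, by analogy with the sense of induction of this catalyst class with heteroatom nucleophiles and cinnamyl carbonates; should a trial show the opposite sense, the (Ra,Rc,Rc) ligand is used with no other change.

Remark: where one step makes or breaks two identical bonds (steps 1 and 3, and the two acetal cleavages in step 12), the singly reacted species are not listed as separate compounds.

**Route**

Step 1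
Reactants: 1 2,4-dihydroxyacetophenone
Product: 2 1-(2,4-dihydroxy-3,5-diiodophenyl)ethanone
Conditions: N-iodosuccinimide (2.1 equiv), CF3CO2H (10 mol %), MeCN, 0 °C to rt
Reagents that add atoms: N-iodosuccinimide, O=C1CCC(=O)N1I
Why: Electrophilic aromatic iodination: C3 and C5 are each ortho or para to both hydroxyl groups while C6 is deactivated by the acetyl group, so two equivalents of the iodonium source should give only the 3,5-diiodide.

Step 2
Reactants: 2 1-(2,4-dihydroxy-3,5-diiodophenyl)ethanone
Product: 3 1-[2-hydroxy-3,5-diiodo-4-(methoxymethoxy)phenyl]ethanone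
Conditions: MOMCl (1.1 equiv), K2CO3 (1.5 equiv), acetone, 0 °C to rt
Reagents that add atoms: chloromethyl methyl ether, COCCl
Why: Williamson-type alkylation of the more acidic C4 phenoxide; the C2 hydroxyl is locked in a hydrogen bond to the acetyl carbonyl and stays free for the later etherification.

Step 3
Reactants: 3 1-[2-hydroxy-3,5-diiodo-4-(methoxymethoxy)phenyl]ethanone; 4 prenylboronic acid pinacol ester
Product: 5 1-[2-hydroxy-4-(methoxymethoxy)-3,5-bis(3-methylbut-2-en-1-yl)phenyl]ethanone
Conditions: 4 (3 equiv), PdCl2(dppf) (10 mol %), Cs2CO3 (4 equiv), THF/H2O 10:1, 65 °C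
Reagents that add atoms: none
Why: Double Suzuki–Miyaura coupling of aryl iodides with an allylic pinacol boronate: reductive elimination through the unsubstituted terminus of the prenyl–palladium intermediate should give linear prenyl groups, and the ketone, free phenol and acetal are inert to aqueous carbonate.

Step 4
Reactants: 6 3-bromo-4-hydroxybenzaldehyde
Product: 7 3-bromo-4-(methoxymethoxy)benzaldehyde
Conditions: MOMCl (1.2 equiv), K2CO3 (2 equiv), acetone, 0 °C to rt
Reagents that add atoms: chloromethyl methyl ether, COCCl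
Why: Williamson-type protection of the only phenol as a base-stable acetal that tolerates every later step up to the final acid treatment.

Step 5
Reactants: 7 3-bromo-4-(methoxymethoxy)benzaldehyde; 8 ethyl (triphenylphosphoranylidene)acetate
Product: 9 ethyl (E)-3-[3-bromo-4-(methoxymethoxy)phenyl]prop-2-enoate
Conditions: 8 (1.15 equiv), CH2Cl2, rt to 40 °C
Reagents that add atoms: none
Why: Wittig olefination with a stabilised ylide, which gives the (E)-cinnamate with aromatic aldehydes; the aldehyde is consumed here so that the allylic boronate of the next step cannot add to it.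

Step 6
Reactants: 9 ethyl (E)-3-[3-bromo-4-(methoxymethoxy)phenyl]prop-2-enoate; 4 prenylboronic acid pinacol ester
Product: 10 ethyl (E)-3-[4-(methoxymethoxy)-3-(3-methylbut-2-en-1-yl)phenyl]prop-2-enoate
Conditions: 4 (1.5 equiv), PdCl2(dppf) (5 mol %), Cs2CO3 (2 equiv), THF/H2O 10:1, 65 °C
Reagents that add atoms: none
Why: Suzuki–Miyaura coupling as in step 3, on an aryl bromide activated by the para acrylate; the ethyl ester should survive the short exposure to aqueous carbonate.

Step 7
Reactants: 10 ethyl (E)-3-[4-(methoxymethoxy)-3-(3-methylbut-2-en-1-yl)phenyl]prop-2-enoate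
Product: 11 (E)-3-[4-(methoxymethoxy)-3-(3-methylbut-2-en-1-yl)phenyl]prop-2-en-1-ol
Conditions: i-Bu2AlH (2.3 equiv), CH2Cl2, −78 °C; KNaC4H4O6 (aq.)
Reagents that add atoms: none
Why: 1,2-Reduction of the conjugated ester by the aluminium hydride at low temperature gives the allylic alcohol without touching the olefins or the acetal.

Step 8
Reactants: 11 (E)-3-[4-(methoxymethoxy)-3-(3-methylbut-2-en-1-yl)phenyl]prop-2-en-1-ol
Product: 12 methyl (E)-3-[4-(methoxymethoxy)-3-(3-methylbut-2-en-1-yl)phenyl]prop-2-en-1-yl carbonate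
Conditions: ClCO2Me (1.5 equiv), pyridine (2 equiv), CH2Cl2, 0 °C
Reagents that add atoms: methyl chloroformate, COC(=O)Cl
Why: Acylation of the primary allylic alcohol with a chloroformate gives the linear carbonate, the standard leaving group for iridium-catalysed allylic substitution.

Step 9
Reactants: 5 1-[2-hydroxy-4-(methoxymethoxy)-3,5-bis(3-methylbut-2-en-1-yl)phenyl]ethanone; 12 methyl (E)-3-[4-(methoxymethoxy)-3-(3-methylbut-2-en-1-yl)phenyl]prop-2-en-1-yl carbonate
Product: 14 1-[4-(methoxymethoxy)-2-{[(1S)-1-[4-(methoxymethoxy)-3-(3-methylbut-2-en-1-yl)phenyl]prop-2-en-1-yl]oxy}-3,5-bis(3-methylbut-2-en-1-yl)phenyl]ethanone, via lithium aryloxide 13 (not isolated)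
Conditions: 5 (1.3 equiv), LiN(SiMe3)2 (1.3 equiv), THF, 0 °C; then 12 (1.0 equiv), [Ir(cod)Cl]2 (2 mol %), (Sa,Sc,Sc)-N,N-bis(1-phenylethyl)dinaphtho[2,1-d:1′,2′-f][1,3,2]dioxaphosphepin-4-amine (4 mol %, pre-activated with n-PrNH2), THF, 40 °C
Reagents that add atoms: none
Why: Iridium-catalysed asymmetric allylic etherification with a cyclometalated iridium–phosphoramidite catalyst: the aryloxide attacks the allyliridium complex at its aryl-substituted terminus, which gives the branched ether, and the chiral ligand fixes the face of attack, which sets C2 as (S), while the methyl ketone and both acetals are spectators.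

Step 10
Reactants: 14 1-[4-(methoxymethoxy)-2-{[(1S)-1-[4-(methoxymethoxy)-3-(3-methylbut-2-en-1-yl)phenyl]prop-2-en-1-yl]oxy}-3,5-bis(3-methylbut-2-en-1-yl)phenyl]ethanone
Product: 16 tert-butyldimethylsilyl enol ether of ketone 14 (RCM precursor), via potassium enolate 15 (not isolated)
Conditions: KN(SiMe3)2 (1.15 equiv), THF, −78 °C; TBSCl (1.4 equiv), −78 to 0 °C; NaHCO3 (aq.) work-up, Et3N-deactivated silica
Reagents that add atoms: tert-butyldimethylsilyl chloride, CC(C)(C)[Si](C)(C)Cl
Why: Kinetic deprotonation of the methyl ketone by a hindered amide base and O-silylation of the potassium enolate give the silyl enol ether under non-acidic conditions, so that the ionisable benzylic allylic ether at C2 and the acetals are never exposed to a silyl triflate.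

Step 11
Reactants: 16 tert-butyldimethylsilyl enol ether of ketone 14
Product: 17 (2S)-4-[(tert-butyldimethylsilyl)oxy]-7-(methoxymethoxy)-2-[4-(methoxymethoxy)-3-(3-methylbut-2-en-1-yl)phenyl]-6,8-bis(3-methylbut-2-en-1-yl)-2H-chromene
Conditions: (H2IMes)(PCy3)Cl2Ru=CHPh (second-generation Grubbs catalyst, 7.5 mol %), degassed CH2Cl2 (0.005 M), 40 °C, argon sparge, dark; filtration through Et3N-deactivated silica, used at once
Reagents that add atoms: none
Why: After phosphine loss the ruthenium benzylidene exchanges onto the monosubstituted C2 vinyl group to give the C3 alkylidene, which adds across the 1,1-disubstituted enol ether with ruthenium on the CH2 terminus and C3 on C4; cycloreversion of the ruthenacyclobutane releases the 4-silyloxy-2H-chromene and Ru=CH2, which carries the chain with loss of ethylene. The closest known reaction type is ring-closing metathesis of olefin-tethered silyl enol ethers to cyclic silyl enol ethers, including aryl ketone enol ethers with an ortho heteroatom-linked allyl group that close to benzo-fused six-membered rings. Ring C closes as a six-membered ring by joining two ortho substituents of ring A, so the reacting carbons are held close by the arene and the O1–C2 bond. No stereocentre is created, and C2, set in step 9, keeps its (S) configuration because neither its C–H nor its C–O bond takes part. The step needs the six-ring closure onto the enol ether to outrun the seven-ring closure of the same alkylidene onto the C8 prenyl olefin and any intermolecular metathesis; the shorter tether, the lower reactivity of trisubstituted olefins and high dilution should secure this, and the metallacycle regiochemistry keeps ruthenium off the oxygen-bearing carbon. Mild temperature, exclusion of light and immediate use of 17 guard against migration of the allylic double bond and electrocyclic opening of the 2H-chromene.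

Step 12
Reactants: 17 (2S)-4-[(tert-butyldimethylsilyl)oxy]-7-(methoxymethoxy)-2-[4-(methoxymethoxy)-3-(3-methylbut-2-en-1-yl)phenyl]-6,8-bis(3-methylbut-2-en-1-yl)-2H-chromene
Product: 19 (2S)-7-hydroxy-2-[4-hydroxy-3-(3-methylbut-2-en-1-yl)phenyl]-6,8-bis(3-methylbut-2-en-1-yl)-2,3-dihydro-4H-chromen-4-one (target), via flavanone bis(methoxymethyl) ether 18 (not isolated)
Conditions: HCl (3 M aq.), MeOH/THF 4:1, 0 to 40 °C, monitored; NaHCO3 (aq.) quench
Reagents that add atoms: none
Why: Acid-catalysed solvolysis: protonation of the enol ether at C3 and loss of silicon give the C4 ketone without a flavanone enolate that could open ring C by β-elimination of the O1 aryloxide and racemise C2, and the same dilute acid then hydrolyses both methoxymethyl acetals at a temperature at which the prenyl olefins should not add the neighbouring phenols.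

**Compound list**

1 | 2,4-dihydroxyacetophenone | CC(=O)c1ccc(O)cc1O | starting material
2 | 1-(2,4-dihydroxy-3,5-diiodophenyl)ethanone | CC(=O)c1cc(I)c(O)c(I)c1O | intermediate
3 | 1-[2-hydroxy-3,5-diiodo-4-(methoxymethoxy)phenyl]ethanone | CC(=O)c1cc(I)c(OCOC)c(I)c1O | intermediate
4 | 4,4,5,5-tetramethyl-2-(3-methylbut-2-en-1-yl)-1,3,2-dioxaborolane (prenylboronic acid pinacol ester) | CC(C)=CCB1OC(C)(C)C(C)(C)O1 | starting material
5 | 1-[2-hydroxy-4-(methoxymethoxy)-3,5-bis(3-methylbut-2-en-1-yl)phenyl]ethanone | CC(=O)c1cc(CC=C(C)C)c(OCOC)c(CC=C(C)C)c1O | intermediate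
6 | 3-bromo-4-hydroxybenzaldehyde | O=Cc1ccc(O)c(Br)c1 | starting material
7 | 3-bromo-4-(methoxymethoxy)benzaldehyde | COCOc1ccc(C=O)cc1Br | intermediate
8 | ethyl (triphenylphosphoranylidene)acetate | CCOC(=O)C=P(c1ccccc1)(c1ccccc1)c1ccccc1 | starting material
9 | ethyl (E)-3-[3-bromo-4-(methoxymethoxy)phenyl]prop-2-enoate | CCOC(=O)/C=C/c1ccc(OCOC)c(Br)c1 | intermediate
10 | ethyl (E)-3-[4-(methoxymethoxy)-3-(3-methylbut-2-en-1-yl)phenyl]prop-2-enoate | CCOC(=O)/C=C/c1ccc(OCOC)c(CC=C(C)C)c1 | intermediate
11 | (E)-3-[4-(methoxymethoxy)-3-(3-methylbut-2-en-1-yl)phenyl]prop-2-en-1-ol | OC/C=C/c1ccc(OCOC)c(CC=C(C)C)c1 | intermediate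
12 | methyl (E)-3-[4-(methoxymethoxy)-3-(3-methylbut-2-en-1-yl)phenyl]prop-2-en-1-yl carbonate | COC(=O)OC/C=C/c1ccc(OCOC)c(CC=C(C)C)c1 | intermediate
13 | lithium 2-acetyl-5-(methoxymethoxy)-4,6-bis(3-methylbut-2-en-1-yl)phenolate | [Li+].CC(=O)c1cc(CC=C(C)C)c(OCOC)c(CC=C(C)C)c1[O-] | intermediate
14 | 1-[4-(methoxymethoxy)-2-{[(1S)-1-[4-(methoxymethoxy)-3-(3-methylbut-2-en-1-yl)phenyl]prop-2-en-1-yl]oxy}-3,5-bis(3-methylbut-2-en-1-yl)phenyl]ethanone | C=C[C@H](Oc1c(C(C)=O)cc(CC=C(C)C)c(OCOC)c1CC=C(C)C)c1ccc(OCOC)c(CC=C(C)C)c1 | intermediate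
15 | potassium enolate of 14 (potassium 1-aryl-ethen-1-olate, (S) at the ether carbon) | [K+].C=C[C@H](Oc1c(C(=C)[O-])cc(CC=C(C)C)c(OCOC)c1CC=C(C)C)c1ccc(OCOC)c(CC=C(C)C)c1 | intermediate
16 | tert-butyl({1-[4-(methoxymethoxy)-2-{[(1S)-1-[4-(methoxymethoxy)-3-(3-methylbut-2-en-1-yl)phenyl]prop-2-en-1-yl]oxy}-3,5-bis(3-methylbut-2-en-1-yl)phenyl]ethenyl}oxy)dimethylsilane | C=C[C@H](Oc1c(C(=C)O[Si](C)(C)C(C)(C)C)cc(CC=C(C)C)c(OCOC)c1CC=C(C)C)c1ccc(OCOC)c(CC=C(C)C)c1 | intermediate
17 | (2S)-4-[(tert-butyldimethylsilyl)oxy]-7-(methoxymethoxy)-2-[4-(methoxymethoxy)-3-(3-methylbut-2-en-1-yl)phenyl]-6,8-bis(3-methylbut-2-en-1-yl)-2H-chromene | CC(C)=CCc1cc([C@@H]2C=C(O[Si](C)(C)C(C)(C)C)c3cc(CC=C(C)C)c(OCOC)c(CC=C(C)C)c3O2)ccc1OCOC | intermediate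
18 | (2S)-7-(methoxymethoxy)-2-[4-(methoxymethoxy)-3-(3-methylbut-2-en-1-yl)phenyl]-6,8-bis(3-methylbut-2-en-1-yl)-2,3-dihydro-4H-chromen-4-one | CC(C)=CCc1cc([C@@H]2CC(=O)c3cc(CC=C(C)C)c(OCOC)c(CC=C(C)C)c3O2)ccc1OCOC | intermediate
19 | (2S)-7-hydroxy-2-[4-hydroxy-3-(3-methylbut-2-en-1-yl)phenyl]-6,8-bis(3-methylbut-2-en-1-yl)-2,3-dihydro-4H-chromen-4-one | CC(C)=CCc1cc([C@@H]2CC(=O)c3cc(CC=C(C)C)c(O)c(CC=C(C)C)c3O2)ccc1O | target

**Step count and risks**

Total step count: 12. Longest linear sequence: 9 steps (6 to 19, steps 4 to 12).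

Steps most likely to fail:

1. Step 11 (ring-closing metathesis). The C3 alkylidene may close onto the C8 prenyl olefin with loss of isobutene and form a seven-membered ring. The catalyst may also be trapped as an oxygen-stabilised carbene on the enol ether, or ruthenium hydrides may move the allylic double bond. The fallback avoids metathesis, sets out from 5 and 7 and comes back at 18.
   - Stille coupling of 7 with tributyl(3-methylbut-2-en-1-yl)stannane (Pd(PPh3)4, DMF, 90 °C) should give 4-(methoxymethoxy)-3-(3-methylbut-2-en-1-yl)benzaldehyde F1.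
   - Claisen–Schmidt condensation of F1 with 5 (KOH, EtOH/H2O, rt) should give the (E)-2′-hydroxychalcone F2.
   - NaOAc in refluxing EtOH should cyclise F2 by oxa-Michael addition to the racemic flavanone bis(methoxymethyl) ether F3.
   - Kinetic resolution of F3 by asymmetric transfer hydrogenation (RuCl(p-cymene)[(R,R)-TsDPEN], HCO2H/Et3N) should reduce the (2R)-enantiomer to the (2R,4R)-cis-flavan-4-ol F4 and leave the (2S)-ketone 18. This is separated and taken through the conditions of step 12.

2. Step 9 (allylic etherification). The chelated, doubly ortho-substituted aryloxide may attack the allyliridium intermediate slowly. The product ether may also re-ionise on the catalyst, which would erode the branched-to-linear ratio and the enantiomeric purity. The fallback separates the setting of the stereocentre from the C–O coupling, sets out from 12 and 5 and comes back at 14.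
   - The same iridium catalyst with the small nucleophile KOSiEt3 should give the branched (S)-triethylsilyl ether F5.
   - Bu4NF should free (1S)-1-[4-(methoxymethoxy)-3-(3-methylbut-2-en-1-yl)phenyl]prop-2-en-1-ol F6.
   - LiN(SiMe3)2 and di-tert-butyl dicarbonate should give the (S)-tert-butyl carbonate F7.
   - Enantiospecific rhodium-catalysed allylic etherification (RhCl(PPh3)3, P(OMe)3, THF, 0 °C to rt) proceeds with net retention and is suited to ortho-substituted aryloxides. With the sodium aryloxide F8 (from 5 and NaN(SiMe3)2) it should give 14.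

3. Step 3 (double prenyl coupling). The sequence may stall after the first coupling because the C3 iodide is hindered. Protodeiodination may occur, or the prenyl group may be transferred through its tertiary terminus. The fallback installs unbranched allyl groups first, sets out from 3 and comes back at 5.
   - Stille coupling of 3 with allyltributylstannane (Pd(PPh3)4, DMF, 90 °C) should give 1-[2-hydroxy-4-(methoxymethoxy)-3,5-di(prop-2-en-1-yl)phenyl]ethanone F9.
   - Olefin cross-metathesis of F9 with excess 2-methylbut-2-ene ((H2IMes)(PCy3)Cl2Ru=CHPh, second-generation Grubbs catalyst, CH2Cl2, 40 °C) should convert both allyl groups into prenyl groups and give 5.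

**Further compounds**

F1 | step 11 | 4-(methoxymethoxy)-3-(3-methylbut-2-en-1-yl)benzaldehyde | COCOc1ccc(C=O)cc1CC=C(C)C
F2 | step 11 | (E)-1-[2-hydroxy-4-(methoxymethoxy)-3,5-bis(3-methylbut-2-en-1-yl)phenyl]-3-[4-(methoxymethoxy)-3-(3-methylbut-2-en-1-yl)phenyl]prop-2-en-1-one | CC(C)=CCc1cc(/C=C/C(=O)c2cc(CC=C(C)C)c(OCOC)c(CC=C(C)C)c2O)ccc1OCOC
F3 | step 11 | racemic 7-(methoxymethoxy)-2-[4-(methoxymethoxy)-3-(3-methylbut-2-en-1-yl)phenyl]-6,8-bis(3-methylbut-2-en-1-yl)-2,3-dihydro-4H-chromen-4-one | CC(C)=CCc1cc(C2CC(=O)c3cc(CC=C(C)C)c(OCOC)c(CC=C(C)C)c3O2)ccc1OCOC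
F4 | step 11 | (2R,4R)-7-(methoxymethoxy)-2-[4-(methoxymethoxy)-3-(3-methylbut-2-en-1-yl)phenyl]-6,8-bis(3-methylbut-2-en-1-yl)-3,4-dihydro-2H-chromen-4-ol | CC(C)=CCc1cc([C@H]2C[C@@H](O)c3cc(CC=C(C)C)c(OCOC)c(CC=C(C)C)c3O2)ccc1OCOC
F5 | step 9 | triethyl{[(1S)-1-[4-(methoxymethoxy)-3-(3-methylbut-2-en-1-yl)phenyl]prop-2-en-1-yl]oxy}silane | C=C[C@H](O[Si](CC)(CC)CC)c1ccc(OCOC)c(CC=C(C)C)c1
F6 | step 9 | (1S)-1-[4-(methoxymethoxy)-3-(3-methylbut-2-en-1-yl)phenyl]prop-2-en-1-ol | C=C[C@H](O)c1ccc(OCOC)c(CC=C(C)C)c1
F7 | step 9 | tert-butyl (1S)-1-[4-(methoxymethoxy)-3-(3-methylbut-2-en-1-yl)phenyl]prop-2-en-1-yl carbonate | C=C[C@H](OC(=O)OC(C)(C)C)c1ccc(OCOC)c(CC=C(C)C)c1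
F8 | step 9 | sodium 2-acetyl-5-(methoxymethoxy)-4,6-bis(3-methylbut-2-en-1-yl)phenolate | [Na+].CC(=O)c1cc(CC=C(C)C)c(OCOC)c(CC=C(C)C)c1[O-]
F9 | step 3 | 1-[2-hydroxy-4-(methoxymethoxy)-3,5-di(prop-2-en-1-yl)phenyl]ethanone | CC(=O)c1cc(CC=C)c(OCOC)c(CC=C)c1O
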